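## Retrosynthetic overview
1. Target 16 comes from TBS ether 15. The 15-membered ring is closed last by an intramolecular Stille coupling (ArCH2–SnBu3 with the tetrasubstituted enol triflate, C1′–C2′). This step also creates the only oxidation-sensitive alkene, after all epoxidations are finished.
2. Seco compound 14: the hindered tertiary benzoate C–O bond is made intermolecularly from stannyl acid 13 and tertiary bromohydrin 9.
3. Bromohydrin 9 comes from the geranyl chain of triflate 7 by one double ent-Shi epoxidation (sets C9′, C10′, C13′). Terminal-selective SN2 opening with bromide then gives C13′–Br with inversion.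
4. Triflate 7 comes from prochiral 2-geranyl-2-methylcyclohexane-1,3-dione 3 by CBS desymmetrisation (C7′ and the carbinol), Appel inversion (C6′–Br), α-methylation and enol triflation. Dione 3 comes from dione 1 and geranyl bromide 2.
5. Ring order: the carbocycle is bought in 1, then two oxiranes are made (one is re-opened), and the macrolactone is closed last.

**Assumption:** the SMILES is read literally, so the terpenoid part is C19 (a geranyl chain on the quaternary ring carbon) and the lactone is 15-membered. (S)-Me-CBS and the L-fructose-derived (ent-)Shi ketone are treated as purchasable catalysts.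

**Locants:** C1′ is the ArCH2 carbon. C2′=C3′(Me) is the ring alkene. C6′ is the ring CHBr and C7′ the quaternary carbon. C8′H2 links C7′ to the epoxide C9′/C10′(Me). C13′ is the chain CHBr and C14′ is CMe2O.

**Target descriptors:** C6′ S, C7′ S, C9′ S, C10′ S, C13′ R. Br at C6′ is cis to the C7′ methyl and trans to C8′. The epoxide is derived from an E-alkene.

## Route

**Step 1**
- Reactants: 1 2-methylcyclohexane-1,3-dione; 2 geranyl bromide
- Product: 3 2-[(2E)-3,7-dimethylocta-2,6-dienyl]-2-methylcyclohexane-1,3-dione
- Conditions: 1 M aq NaOH (1.0 equiv), Bu4NI (5 mol %), rt, 36 h; dilute HCl work-up (hydrolyses the O-alkyl by-product back to 1)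
- Reagents that add atoms: none
- Why: SN2 C-alkylation of the stabilised 1,3-dione enolate with an allylic bromide keeps the E-alkene and gives a prochiral quaternary carbon, so no stereocentre is formed yet.

**Step 2**
- Reactants: 3
- Product: 4 (2R,3R)-2-geranyl-3-hydroxy-2-methylcyclohexan-1-one (OH cis to geranyl, trans to CH3)
- Conditions: (S)-Me-CBS (0.3 equiv), catecholborane (1.2 equiv), PhNEt2, toluene, −78 → −60 °C
- Reagents that add atoms: none
- Why: In this Corey–Bakshi–Shibata enantiotopic-group-selective reduction the catalyst treats the quaternary carbon as the large group and gives the (R)-carbinol, while hydride enters anti to geranyl, so only one carbonyl satisfies both demands and C7′ and C6′–O are set together.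

**Step 3**
- Reactants: 4
- Product: 5 (2S,3S)-3-bromo-2-geranyl-2-methylcyclohexan-1-one (Br trans to geranyl, cis to CH3)
- Conditions: CBr4, PPh3, 2,6-lutidine, toluene, 70 °C
- Reagents that add atoms: carbon tetrabromide, BrC(Br)(Br)Br
- Why: The Appel reaction displaces the axial oxyphosphonium by SN2 with inversion to give the equatorial bromide, helped because the quaternary α-carbon blocks E1cB and the adjacent C=O disfavours cationic 1,2-shifts.

**Step 4**
- Reactants: 5
- Product: 6 (2S,3S,6RS)-3-bromo-2-geranyl-2,6-dimethylcyclohexan-1-one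
- Conditions: LDA, THF, −78 °C; MeI, DMPU, −78 → −20 °C
- Reagents that add atoms: iodomethane, CI
- Why: Kinetic enolate alkylation can occur only at the single enolisable α-carbon, and the new C3′ centre is an inconsequential mixture that is destroyed in Step 5.

**Step 5**
- Reactants: 6
- Product: 7 (5S,6S)-5-bromo-6-geranyl-2,6-dimethylcyclohex-1-en-1-yl triflate
- Conditions: KHMDS, THF, −78 → 0 °C; Comins' reagent, −78 °C → rt
- Reagents that add atoms: Comins' reagent, ClC1=CN=C(C=C1)N(S(=O)(=O)C(F)(F)F)S(=O)(=O)C(F)(F)F
- Why: O-triflation of the only possible (tetrasubstituted) enolate is the 2,2,6-trialkylcyclohexanone case, and the equatorial bromide has no antiperiplanar H for E2.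

**Step 6**
- Reactants: 7
- Product: 8 bis-epoxide, (5S,6S)-5-bromo-6-{[(2S,3S)-3-{2-[(2S)-3,3-dimethyloxiran-2-yl]ethyl}-3-methyloxiran-2-yl]methyl}-2,6-dimethylcyclohex-1-en-1-yl triflate
- Conditions: ent-Shi ketone (0.6 equiv), Oxone, K2CO3, Bu4NHSO4, MeCN–DMM / borate–EDTA buffer (pH ≈ 10.5), 0 °C, 3 h; minor diastereomers removed by chromatography
- Reagents that add atoms: Oxone (KHSO5), [K+].[O-]S(=O)(=O)OO
- Why: Shi asymmetric epoxidation through the spiro dioxirane transition state gives, with the L-series catalyst, (S,S) from the E-trisubstituted alkene and (S) from the prenyl terminus under reagent control, and the electron-poor, hindered enol triflate is inert.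

**Step 7**
- Reactants: 8
- Product: 9 (5S,6S)-5-bromo-6-{[(2S,3S)-3-[(3R)-3-bromo-4-hydroxy-4-methylpentyl]-3-methyloxiran-2-yl]methyl}-2,6-dimethylcyclohex-1-en-1-yl triflate
- Conditions: Li2NiBr4 (1.1 equiv, 0.4 M in THF), THF, −20 → 0 °C, stopped at about 85 % conversion; pH 7 phosphate quench
- Reagents that add atoms: dilithium tetrabromonickelate, [Li+].[Li+].[Ni+2].[Br-].[Br-].[Br-].[Br-]
- Why: Soft bromide opens the epoxide by SN2 at the secondary carbon with inversion (S-epoxide to R-bromide), and the terminal oxirane reacts first because C9′ of the internal one carries a neopentyl-type substituent.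

**Step 8**
- Reactants: 10 4-hydroxy-3-methylbenzoic acid
- Product: 11 tert-butyldimethylsilyl 4-(tert-butyldimethylsilyloxy)-3-methylbenzoate
- Conditions: TBSCl (2.3 equiv), imidazole, DMF, rt
- Reagents that add atoms: TBSCl, CC(C)(C)[Si](C)(C)Cl
- Why: Exhaustive silylation masks both acidic protons for the radical and organometallic steps that follow.

**Step 9**
- Reactants: 11
- Product: 12 tert-butyldimethylsilyl 3-(bromomethyl)-4-(tert-butyldimethylsilyloxy)benzoate
- Conditions: NBS, AIBN, PhCF3, 85 °C
- Reagents that add atoms: NBS, O=C1CCC(=O)N1Br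
- Why: Wohl–Ziegler bromination occurs at the only benzylic C–H position.

**Step 10**
- Reactants: 12
- Product: 13 4-(tert-butyldimethylsilyloxy)-3-[(tributylstannyl)methyl]benzoic acid
- Conditions: (Bu3Sn)2, Pd(PPh3)4 (2 mol %), toluene, 90 °C; then 5 % aq citric acid–THF, rt
- Reagents that add atoms: hexabutylditin, CCCC[Sn](CCCC)(CCCC)[Sn](CCCC)(CCCC)CCCC
- Why: Pd(0)-catalysed stannylation of the benzylic bromide with a distannane installs the tin, and the labile silyl ester hydrolyses on mild acidic work-up while the aryl TBS ether and the C–Sn bond survive.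

**Step 11**
- Reactants: 9; 13 (2–3 equiv)
- Product: 14 seco ester (tertiary 4-TBSO-3-(Bu3SnCH2)benzoate of 9)
- Conditions: MNBA, DMAP (stoichiometric), Et3N, CH2Cl2 (0.3 M), rt → 35 °C, 48 h
- Reagents that add atoms: none
- Why: Shiina mixed-anhydride esterification delivers the acyl group by DMAP transfer with carboxylate as general base, and being halide-free and only weakly basic it leaves the internal epoxide unopened and the bromohydrin unclosed, with no stereocentre touched.

**Step 12**
- Reactants: 14
- Product: 15 O-TBS macrolactone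
- Conditions: Pd2(dba)3·CHCl3 (15 mol %), AsPh3 (0.6 equiv), NMP–THF, 55 °C, syringe-pump addition to 1 mM
- Reagents that add atoms: none
- Why: This Stille macrocyclisation (Farina conditions) uses a 2,6,6-trisubstituted cyclohexenyl triflate, a proven Stille electrophile, with a benzylstannane stable enough for slow high-dilution coupling, and the secondary bromides, epoxide and ester are inert to Pd(0)/AsPh3.

**Step 13**
- Reactants: 15
- Product: 16 target (CID 46880797)
- Conditions: TBAF/AcOH (1:1), THF, 0 °C, 15 min
- Reagents that add atoms: none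
- Why: Buffered fluoride cleaves the electron-poor aryl silyl ether rapidly and is not basic enough to affect the bromides, epoxide or lactone.

## Compound list

| No. | Name | SMILES | Role |
|---|---|---|---|
| 1 | 2-methylcyclohexane-1,3-dione | `CC1C(=O)CCCC1=O` | starting material |
| 2 | geranyl bromide | `CC(C)=CCC/C(C)=C/CBr` | starting material |
| 3 | 2-geranyl-2-methylcyclohexane-1,3-dione | `CC(C)=CCC/C(C)=C/CC1(C)C(=O)CCCC1=O` | intermediate |
| 4 | (2R,3R)-2-geranyl-3-hydroxy-2-methylcyclohexanone | `CC(C)=CCC/C(C)=C/C[C@]1(C)[C@H](O)CCCC1=O` | intermediate |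
| 5 | (2S,3S)-3-bromo-2-geranyl-2-methylcyclohexanone | `CC(C)=CCC/C(C)=C/C[C@]1(C)[C@@H](Br)CCCC1=O` | intermediate |
| 6 | (2S,3S,6RS)-3-bromo-2-geranyl-2,6-dimethylcyclohexanone | `CC(C)=CCC/C(C)=C/C[C@]1(C)[C@@H](Br)CCC(C)C1=O` | intermediate |
| 7 | (5S,6S)-5-bromo-6-geranyl-2,6-dimethylcyclohex-1-enyl triflate | `CC(C)=CCC/C(C)=C/C[C@]1(C)[C@@H](Br)CCC(C)=C1OS(=O)(=O)C(F)(F)F` | intermediate |
| 8 | bis-epoxide (C9′S, C10′S, C13′S; ring 5S,6S) | `CC1(C)O[C@H]1CC[C@]2(C)O[C@H]2C[C@]3(C)[C@@H](Br)CCC(C)=C3OS(=O)(=O)C(F)(F)F` | intermediate |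
| 9 | epoxy bromohydrin triflate (C13′R) | `CC(C)(O)[C@H](Br)CC[C@]1(C)O[C@H]1C[C@]2(C)[C@@H](Br)CCC(C)=C2OS(=O)(=O)C(F)(F)F` | intermediate |
| 10 | 4-hydroxy-3-methylbenzoic acid | `Cc1cc(ccc1O)C(=O)O` | starting material |
| 11 | TBS 4-(TBSO)-3-methylbenzoate | `Cc1cc(ccc1O[Si](C)(C)C(C)(C)C)C(=O)O[Si](C)(C)C(C)(C)C` | intermediate |
| 12 | TBS 3-(bromomethyl)-4-(TBSO)benzoate | `BrCc1cc(ccc1O[Si](C)(C)C(C)(C)C)C(=O)O[Si](C)(C)C(C)(C)C` | intermediate |
| 13 | 4-(TBSO)-3-[(tributylstannyl)methyl]benzoic acid | `CCCC[Sn](CCCC)(CCCC)Cc1cc(ccc1O[Si](C)(C)C(C)(C)C)C(=O)O` | intermediate |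
| 14 | seco stannyl-ester triflate | `CCCC[Sn](CCCC)(CCCC)Cc1cc(ccc1O[Si](C)(C)C(C)(C)C)C(=O)OC(C)(C)[C@H](Br)CC[C@]2(C)O[C@H]2C[C@]3(C)[C@@H](Br)CCC(C)=C3OS(=O)(=O)C(F)(F)F` | intermediate |
| 15 | O-TBS macrolactone | `CC1=C2Cc3cc(ccc3O[Si](C)(C)C(C)(C)C)C(=O)OC(C)(C)[C@H](Br)CC[C@]3(C)O[C@H]3C[C@]2(C)[C@@H](Br)CC1` | intermediate |
| 16 | target: 15-membered 4-hydroxybenzoate macrolactone (C6′S, C7′S, C9′S, C10′S, C13′R) | `CC1=C2Cc3cc(ccc3O)C(=O)OC(C)(C)[C@H](Br)CC[C@]3(C)O[C@H]3C[C@]2(C)[C@@H](Br)CC1` | target |

## Totals
- **Total steps:** 13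
- **Longest linear sequence:** 10 (Steps 1–7, 11, 12, 13)

## Three steps most likely to fail
1. **Step 12, macro-Stille at a neopentyl, tetrasubstituted triflate.** Fallback: reverse the order of the two unions.
   - Couple intermolecularly first by a Negishi reaction of triflate 8 with the benzylzinc reagent from an allyl-ester analogue of 12.
   - Then close the ring at O–C14′: open the terminal epoxide, convert the tertiary OH to its trichloroacetimidate, free the acid with Pd(0), and let it capture the bromonium-stabilised tertiary cation under base-free high dilution.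
2. **Step 3, SN2 at a carbinol next to a quaternary carbon.** Fallback: abandon displacement. Set C6′–Br and C7′ together by an enantiospecific bromonium-initiated cation–olefin cyclisation (anti addition across an E-trisubstituted alkene, for example from an enantiopure bromohydrin ester ionised with a Lewis acid), and elaborate that ring instead of the dione.
3. **Step 7, terminal versus internal epoxide selectivity, with possible attack of the tertiary alkoxide on the internal epoxide.** Fallback: functionalise the terminus before the ring is attached.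
   - Take geranyl acetate through 6,7-selective ent-Shi epoxidation, Li2NiBr4 opening and TES protection of the tertiary OH.
   - Join it to 1 by Tsuji–Trost allylation, carry out Steps 2–5, perform a single Shi epoxidation, and desilylate with HF·pyridine to reach 9.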